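## Structural features

The target is a germacranolide: a cyclodeca-1(10),4-diene with both trisubstituted ring alkenes Z, and an α-methylene-γ-butyrolactone fused across C6–C7 (C12 carbonyl on O6, C13 the exocyclic methylene). Read from the stereodescriptors (3S,6R,7S,8R,9S), O6 and C11 lie on the same face, so the lactone is cis-fused. C6, C7, C8 and C9 are contiguous and carry all four hydrogens on one face, while the isolated C3 centre has its hydrogen on the opposite face. Three secondary oxygens carry three different groups: acetate at C3, a free hydroxyl at C8, and a (2R,3R)-2,3-dimethyloxirane-2-carboxylate at C9 (the epoxide of an angelate, methyl groups trans). The fragile parts are the methylene lactone (a Michael acceptor, and an acyloxy leaving group β to C8), the epoxy ester, the two allylic esters and a Z,Z-diene in a medium ring prone to transannular reactions. The real difficulties are the ten-membered ring with two Z alkenes and telling O3, O8 and O9 apart. C3 and C8 are 1,6-related, both oxygenated, and each arc between them holds one alkene (C4=C5 in C3–C4–C5–C6–C7–C8, C1=C10 in C3–C2–C1–C10–C9–C8). A C3–C8 bond therefore turns the macrocycle into two fused cyclohexenes in which Z geometry is compulsory: ring B (C3–C8, a carvone ring that also supplies C7 and C11–C13) and ring A; glycol cleavage of the ring-fusion diol returns the macrocycle as the 3,8-dione.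

## Logic of the disconnections

28 ⇒ 27. The O–acetyl bond at C3 is cut last, so no allylic acetate has to survive the hydride steps. The forward step must acylate the allylic C3 hydroxyl in preference to the C8 hydroxyl, which is flanked by C7 and the bulky C9 ester.

27 ⇒ 26 ⇒ 25. The C3–H and C8–H bonds are cut, returning both carbinols to the ketones that the ring-opening step releases. Forward, the non-conjugated α-acyloxy ketone at C8 must be reduced first with hydride entering anti to the C7–C11 and C9–O bonds; the C3 enone then needs catalyst control.

25 ⇒ 24. The C3–C8 bond is re-formed on paper (retro glycol cleavage). The ten-membered ring becomes ring A plus ring B, both Z alkenes become ring-enforced, and no olefination selectivity is needed. Forward, the cleavage must be mild and non-enolising. O9 is already acylated in 24, so the C3/C8 pair is the only glycol and O8/O9 never need to be told apart later.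

24 ⇒ 18 + 22. The C9 O–acyl bond is cut at the triol stage, where C9–OH is the only acylable hydroxyl (the other two are tertiary). Forward, a hindered esterification must spare the epoxide.

22 ⇒ 21 ⇒ 20 ⇒ 19. The acid is taken back to the epoxy alcohol and then to the Z allylic alcohol, so the two epoxide stereocentres come from a reagent-controlled epoxidation. The alkene geometry of 19 supplies the trans methyl groups.

18 ⇒ 17. Only the Si–O9 bond is cut; the silyl ether protects C9 through the enolate chemistry.

17 ⇒ 16. C1=C10 is cut by retro metathesis. Forward, a six-membered ring closes onto a 1,1-disubstituted alkene, and the new alkene is necessarily cis within the ring.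

16 ⇒ 14 + 15. The C2–C3 bond is cut. The allyl nucleophile must add to the ketone and ignore the methylene lactone, which rules out a Grignard reagent.

14 ⇒ 11. The O6–C6 bond is cut with the carboxylate as nucleophile. A sterically controlled γ-oxygenation would place oxygen anti to the C7 side chain (trans), whereas the target lactone is cis; displacement of a trans γ-leaving group by the tethered carboxylate gives the cis fusion by inversion.

11 ⇒ 10 ⇒ 9. C12 is taken back from acid to aldehyde to allylic chloride, a group that tolerates the enolate steps.

9 ⇒ 7 ⇒ 6. The C8–O bond and the silyl ether are cut. The hydroxylation must follow the aldol, since a β-silyloxy enolate is usable and a β-acyloxy one is not.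

6 ⇒ 2 + 3. The C8–C9 aldol bond is cut. Forward, the aldehyde must add trans to the C7 side chain and with syn simple selectivity; the usual anti outcome of a cyclic (E) enolate would give the wrong C9 epimer.

2 ⇒ 1. The C12–Cl bond is cut. The allylic chlorination comes first because after the aldol a second isopropenyl-type alkene (from 3) would compete.

## Other disconnections considered

Alternative 1: The cut is through C2–C3 and C8–C9 at once, giving 3-methyltropone A1 and (1E)-1-acetoxy-2-methylbuta-1,3-diene A2. The forward key step is a thermal exo [6+4] cycloaddition to the bridged trienone A3.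
- In its favour: two C–C bonds and the whole carbocycle form in one step from small achiral partners. Both future ring alkenes are cis by construction, which equals the chosen plan on geometry. It reaches the ten-membered ring in far fewer steps, which is better than the chosen plan.
- Against it here: the thermal reaction gives no absolute control, and regiochemistry with the unsymmetrical A1 and periselectivity against [4+2] are open. A3 carries one carbon too many (the bridging carbonyl), which must be excised while leaving oxygen on both bridgeheads. A3 lacks C11–C13 and O6, which would have to be built stereoselectively from the C6=C7 alkene. Its acetoxy group sits on C9, where the target has the epoxy ester.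
- Comparison: structurally A3 holds the ring but little of the functionality, whereas 24 holds all of it. Mechanistically a concerted, stereospecific pericyclic step is cleaner than a fragmentation leading to a labile dione. On step economy the early advantage is expected to be lost in the post-cycloaddition work, and the chosen plan takes C7 from the chiral pool.

Alternative 2: The cut is at C5–C6 together with the lactone C12–O6 bond, giving the seco iodo-aldehyde ester A4. The forward key step is a Nozaki–Hiyama–Kishi reaction (CrCl2, catalytic NiCl2), whose C6 alkoxide lactonises to A5.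
- In its favour: C3 and the 8,9-diol are set in an open chain by reliable asymmetric methods, which is better than the late, ring-dependent reductions of the chosen plan. No 1,6-dione is formed, which is also better. Ring and lactone arise in one operation and the alkenylchromium chemistry tolerates many functional groups.
- Against it here: both Z trisubstituted alkenes, including the Z iodoalkene, must be built with geometric control; the chosen plan gets them free. C6 is created during macrocyclisation and must come out cis to C11. A5 lacks C13, so a late enolate methylenation on a sensitive macrocycle is needed. After acetonide removal O8 and O9 must be differentiated. The reaction needs excess divalent chromium at high dilution.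
- Comparison: structurally A5 is closer to the target at C3; mechanistically it is a polar macrocyclisation against an entropically free fragmentation. On step economy the linear route to A4 plus methylenation and diol differentiation is expected to be longer than the chosen 18 steps.

Alternative 3: The cut is at C3–C4, giving the seco iodo-aldehyde A6 with the methylene lactone in place. The forward key step is again a Nozaki–Hiyama–Kishi closure, to the macrocyclic C3 alcohol A7.
- In its favour: the ring closure creates the carbinol that must be acetylated as the only free hydroxyl, so acetylation needs no selectivity; this is better than step 18 of the chosen plan. The methylene lactone is already present, which equals the chosen plan. C6–C9 are fixed before cyclisation.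
- Against it here: C3 is set during macrocyclisation under substrate control of uncertain sense. The β,γ-unsaturated aldehyde of A6 is prone to conjugation. The α-branched iodoalkene reacts slowly. Z geometry must again be built in the chain, and the 8,9-acetonide leaves the same O8/O9 differentiation as in Alternative 2.
- Comparison: structurally A7 is two steps from the oxygenation pattern apart from C8/C9; mechanistically it equals Alternative 2. On step economy it is expected to be longer than the chosen plan because of the synthesis of A6.

Key step: step 15

Remark (numbering): germacranolide numbering is used for every intermediate; the lower face of ring B is the face that carries the C7 side chain.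

Assumption: the configurations at C3 and C8 drawn for 16–18 and 24 (trans ring-fusion diol) are those the chemistry is expected to give. Both are erased in step 15, so any diastereomer at these two centres converges on 25.

Step 1
Reactants: 1 (R)-carvone
Product: 2 (R)-10-chlorocarvone [(5R)-5-(3-chloroprop-1-en-2-yl)-2-methylcyclohex-2-en-1-one]
Conditions: Ca(OCl)2, CO2 (dry ice), CH2Cl2/H2O, 0 °C
Reagents that add atoms: calcium hypochlorite, [Ca+2].[O-]Cl.[O-]Cl
Why: Ene-type allylic chlorination by hypochlorous acid takes the electron-rich 1,1-disubstituted alkene and leaves the enone alone; it is done first because it is the only stage with a single isopropenyl-type group, and C7 is not touched.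

Step 2
Reactants: 2 (R)-10-chlorocarvone; 3 methacrolein
Product: 6 syn aldol (5R,6R)-5-(3-chloroprop-1-en-2-yl)-6-[(1R)-1-hydroxy-2-methylprop-2-en-1-yl]-2-methylcyclohex-2-en-1-one, via lithium enolate 4 (not isolated), via titanium enolate 5 (not isolated)
Conditions: LiN(iPr)2, THF, −78 °C; ClTi(OiPr)3, −78 → −40 °C; 3, −78 °C; aq. NH4F
Reagents that add atoms: none
Why: Kinetic α'-deprotonation at C8 and transmetalation give the triisopropoxytitanium enolate, whose aldol addition to the aldehyde carbonyl should occur trans to the C7 side chain. Titanium enolates of cyclic ketones are syn-selective despite their fixed E geometry (boat-like transition state), which is the sense needed for the C9 configuration of the target.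

Step 3
Reactants: 6 syn aldol
Product: 7 C9 tert-butyldimethylsilyl ether of 6 [(5R,6R,1'R) configuration unchanged]
Conditions: TBSOTf, 2,6-lutidine, CH2Cl2, −78 → 0 °C
Reagents that add atoms: tert-butyldimethylsilyl triflate, CC(C)(C)[Si](C)(C)OS(=O)(=O)C(F)(F)F
Why: Silylation of the secondary allylic alcohol blocks retro-aldol and gives a β-silyloxy ketone that can be enolised again without elimination.

Step 4
Reactants: 7 C9 silyl ether
Product: 9 C8 tertiary alcohol (5S,6R)-6-[(1S)-1-(tert-butyldimethylsilyloxy)-2-methylprop-2-en-1-yl]-5-(3-chloroprop-1-en-2-yl)-6-hydroxy-2-methylcyclohex-2-en-1-one, via potassium enolate 8 (not isolated)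
Conditions: KN(SiMe3)2, THF, −78 °C; 2-(phenylsulfonyl)-3-phenyloxaziridine, −78 °C; aq. NH4Cl
Reagents that add atoms: 2-(phenylsulfonyl)-3-phenyloxaziridine, O=S(=O)(N1OC1c1ccccc1)c1ccccc1
Why: Davis oxidation of the tetrasubstituted enolate; the oxaziridine should approach anti to the pseudo-axial C7 side chain, placing the hydroxyl on the upper face. This centre is erased in step 15, so its configuration only decides which diol diastereomer is carried.

Step 5
Reactants: 9 C8 tertiary alcohol
Product: 10 C12 aldehyde (2-substituted acrolein) corresponding to 9
Conditions: N-methylmorpholine N-oxide, KI (cat.), MeCN, rt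
Reagents that add atoms: N-methylmorpholine N-oxide, C[N+]1([O-])CCOCC1
Why: Ganem-type oxidation: the amine N-oxide displaces the allylic chloride and the alkoxyammonium salt eliminates to the enal, without base strong enough to touch the α-ketol or the silyl ether.

Step 6
Reactants: 10 C12 aldehyde
Product: 11 C12 carboxylic acid (2-substituted acrylic acid) corresponding to 9
Conditions: NaClO2, NaH2PO4, 2-methylbut-2-ene, t-BuOH/H2O, 0 °C → rt
Reagents that add atoms: sodium chlorite, [Na+].[O-]Cl=O
Why: Pinnick oxidation converts the enal to the acrylic acid; the scavenger protects the other alkenes from hypochlorous acid.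

Step 7
Reactants: 11 C12 carboxylic acid
Product: 14 cis-fused α-methylene lactone enone (6,12-olide; C3 ketone; C8 hydroxyl free; C9 silyl ether), via tris(trimethylsilyl) dienol ether 12 (not isolated), via C6 bromo enone 13 (not isolated)
Conditions: TMSOTf, Et3N, CH2Cl2, 0 °C; NBS, THF, −78 °C; aq. NaHCO3, 0 °C → rt; citric acid, MeOH
Reagents that add atoms: none
Why: Soft enolisation can only go towards C6 because C8 is quaternary, giving the linear silyl dienol ether; electrophilic bromine should add at its γ-terminus C6 anti to the C7 side chain (vinylogous α-halogenation). The unmasked carboxylate then displaces the allylic bromide by intramolecular SN2 lactonisation with inversion, which places O6 cis to C11.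

Step 8
Reactants: 14 cis-fused lactone enone; 15 allyl bromide
Product: 16 C3 allyl carbinol (trans 3,8-diol; allyl group on the upper face; C9 silyl ether)
Conditions: In (powder), THF/H2O, rt
Reagents that add atoms: none
Why: Barbier-type indium-mediated allylation: the allylindium reagent adds 1,2 to the ketone, activated by chelation with the free C8 hydroxyl, and leaves lactone, acrylate alkene and silyl ether alone. In the chelate the allyl group should enter anti to the pseudo-axial C9 arm, giving the trans diol; this centre is also erased in step 15.

Step 9
Reactants: 16 C3 allyl carbinol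
Product: 17 trans-fused bicyclic 3,8-diol C9 silyl ether (lactone-fused hexahydronaphthalene)
Conditions: second-generation Grubbs catalyst (H2IMes)(PCy3)Cl2Ru=CHPh (5 mol%), CH2Cl2, 40 °C
Reagents that add atoms: none
Why: Ring-closing metathesis between the allyl group and the C10 isopropenyl group forms the six-membered ring A with loss of ethylene. The C1=C10 alkene is cis by ring constraint, and the electron-poor methylene lactone should not compete.

Step 10
Reactants: 17 bicyclic diol silyl ether
Product: 18 bicyclic 3,8,9-triol
Conditions: HF·pyridine, pyridine/THF, 0 °C → rt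
Reagents that add atoms: none
Why: Buffered fluoride desilylation frees the C9 hydroxyl without the basic fluoride that would threaten the methylene lactone, and without acid strong enough to ionise the tertiary allylic alcohol.

Step 11
Reactants: 19 angelic acid
Product: 20 (Z)-2-methylbut-2-en-1-ol
Conditions: LiAlH4, Et2O, 0 °C
Reagents that add atoms: none
Why: Hydride reduction of the unsaturated acid to the allylic alcohol (1,2-reduction), with the Z geometry retained.

Step 12
Reactants: 20 (Z)-2-methylbut-2-en-1-ol
Product: 21 [(2S,3R)-2,3-dimethyloxiran-2-yl]methanol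
Conditions: Ti(OiPr)4 (cat.), L-(+)-diethyl tartrate (cat.), t-BuOOH, 4 Å molecular sieves, CH2Cl2, −20 °C
Reagents that add atoms: tert-butyl hydroperoxide, CC(C)(C)OO
Why: Sharpless asymmetric epoxidation; with L-(+)-tartrate the face attacked is the one that gives the (2S,3R) epoxy alcohol, the same sense as (2S,3R)-epoxynerol from nerol, and the Z alkene fixes the trans methyl groups.

Step 13
Reactants: 21 epoxy alcohol
Product: 22 (2R,3R)-2,3-dimethyloxirane-2-carboxylic acid
Conditions: RuCl3 (cat.), NaIO4, EtOAc/MeCN/H2O, 0 °C → rt
Reagents that add atoms: sodium periodate, [Na+].[O-]I(=O)(=O)=O; water, O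
Why: Catalytic RuO4 (Sharpless conditions) oxidises the primary alcohol to the acid without opening the epoxide; the descriptor at C2 changes from S to R only because the CIP priorities change.

Step 14
Reactants: 18 bicyclic triol; 22 epoxy acid
Product: 24 bicyclic 3,8-diol C9 (2R,3R)-2,3-dimethyloxirane-2-carboxylate (ring-fusion diol precursor), via mixed anhydride 23 (not isolated)
Conditions: 22, 2,4,6-trichlorobenzoyl chloride, Et3N, toluene, rt; then 18, DMAP, toluene, rt → 40 °C
Reagents that add atoms: none
Why: Yamaguchi esterification; the two tertiary hydroxyls do not acylate, so the only secondary hydroxyl (C9) takes the hindered acid, and the mild conditions spare the epoxide. Esterifying here fixes the O8/O9 differentiation before C8 becomes a carbinol.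

Step 15
Reactants: 24 ring-fusion diol ester
Product: 25 (1(10)Z,4Z,6R,7R,9S)-9-[(2R,3R)-2,3-dimethyloxirane-2-carbonyloxy]-3,8-dioxogermacra-1(10),4,11(13)-trien-12,6-olide
Conditions: Pb(OAc)4 (1.1 equiv), pyridine, CH2Cl2, −20 → 0 °C; cold filtration through Celite, crude used at once
Reagents that add atoms: none
Why: Criegee glycol cleavage: one tertiary hydroxyl exchanges with acetate on tetravalent lead, and a two-electron fragmentation breaks C3–C8 to leave a ketone at each carbon and divalent lead. Because the diol of 24 is expected to be trans-diaxial, the cyclic plumbate cannot form; the reaction runs through the open pathway in which pyridine removes the second hydroxyl proton as the antiperiplanar C–C bond breaks. The closest known reaction is the Pb(OAc)4 cleavage of decalin-9,10-diols, including the rigid trans isomer, to cyclodecane-1,6-dione. No ring is closed by bond formation: the ten-membered ring is uncovered when the bond shared by ring A and ring B is cut (ring expansion of a bicyclo[4.4.0] system). No stereocentre is created; C3 and C8 become carbonyl carbons, and C6, C7, C9 and the epoxide are untouched. Both alkenes were cis inside six-membered rings and therefore emerge Z,Z. The step needs chemoselectivity for the one glycol, secured because O9 is acylated and the other oxygens are esters. It also needs freedom from enolisation, so that the lactone carboxylate is not eliminated β to C8, C7 and C9 do not epimerise, C1=C10 does not move into conjugation and no transannular aldol occurs; this is secured by low temperature, a weak base only and immediate use of the product.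

Step 16
Reactants: 25 3,8-dione
Product: 26 (6R,7S,8R,9S)-8-hydroxy-3-oxo analogue of 25 (8-hydroxy enone)
Conditions: NaBH4, CH2Cl2/MeOH (1:1), −78 °C
Reagents that add atoms: none
Why: Chemoselective borohydride reduction: at −78 °C the saturated α-acyloxy ketone should react far faster than the conjugated C3 enone or the methylene lactone. Hydride is expected to enter anti to both flanking bonds (C7–C11 and C9–O), giving the all-cis C7/C8/C9 arrangement (8R).

Step 17
Reactants: 26 8-hydroxy enone
Product: 27 (3S,6R,7S,8R,9S)-3,8-dihydroxy analogue (3,8-diol)
Conditions: (R)-2-methyl-CBS-oxazaborolidine (1 equiv), catecholborane, toluene/CH2Cl2, −78 °C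
Reagents that add atoms: none
Why: Corey–Bakshi–Shibata reduction of the enone: with the α-methyl alkenyl arm (C4) as the large group and C2H2 as the small one, the (R) catalyst should deliver hydride to give the 3S allylic alcohol. Catecholborane at −78 °C reduces 1,2 and spares alkenes, epoxide and esters.

Step 18
Reactants: 27 3,8-diol
Product: 28 target, (1(10)Z,4Z,3S,6R,7S,8R,9S)-3-acetoxy-9-[(2R,3R)-2,3-dimethyloxirane-2-carbonyloxy]-8-hydroxygermacra-1(10),4,11(13)-trien-12,6-olide
Conditions: Ac2O (1.2 equiv), pyridine, CH2Cl2, 0 °C
Reagents that add atoms: acetic anhydride, CC(=O)OC(C)=O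
Why: Selective acetylation of the less hindered allylic C3 hydroxyl; the C8 hydroxyl is flanked by the ring-fusion carbon and the bulky C9 ester. Omitting DMAP and using little excess reagent also limits acyl migration.

## Compound list

1 | (R)-carvone | CC(=C)[C@@H]1CC=C(C)C(=O)C1 | starting material
2 | (R)-10-chlorocarvone | ClCC(=C)[C@@H]1CC=C(C)C(=O)C1 | intermediate
3 | methacrolein | CC(=C)C=O | starting material
4 | lithium enolate of 2 (not isolated) | [Li+].ClCC(=C)[C@@H]1CC=C(C)C([O-])=C1 | intermediate
5 | triisopropoxytitanium enolate of 2 (not isolated) | ClCC(=C)[C@@H]1CC=C(C)C(O[Ti](OC(C)C)(OC(C)C)OC(C)C)=C1 | intermediate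
6 | syn aldol, (5R,6R)-5-(3-chloroprop-1-en-2-yl)-6-[(1R)-1-hydroxy-2-methylprop-2-en-1-yl]-2-methylcyclohex-2-en-1-one | ClCC(=C)[C@@H]1CC=C(C)C(=O)[C@H]1[C@@H](O)C(C)=C | intermediate
7 | C9 tert-butyldimethylsilyl ether of 6 | ClCC(=C)[C@@H]1CC=C(C)C(=O)[C@H]1[C@@H](O[Si](C)(C)C(C)(C)C)C(C)=C | intermediate
8 | potassium enolate of 7 (not isolated) | [K+].ClCC(=C)[C@@H]1CC=C(C)C([O-])=C1[C@@H](O[Si](C)(C)C(C)(C)C)C(C)=C | intermediate
9 | C8 tertiary alcohol, (5S,6R)-6-[(1S)-1-(tert-butyldimethylsilyloxy)-2-methylprop-2-en-1-yl]-5-(3-chloroprop-1-en-2-yl)-6-hydroxy-2-methylcyclohex-2-en-1-one | ClCC(=C)[C@@H]1CC=C(C)C(=O)[C@]1(O)[C@@H](O[Si](C)(C)C(C)(C)C)C(C)=C | intermediate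
10 | C12 aldehyde corresponding to 9 | O=CC(=C)[C@@H]1CC=C(C)C(=O)[C@]1(O)[C@@H](O[Si](C)(C)C(C)(C)C)C(C)=C | intermediate
11 | C12 carboxylic acid corresponding to 9 | OC(=O)C(=C)[C@@H]1CC=C(C)C(=O)[C@]1(O)[C@@H](O[Si](C)(C)C(C)(C)C)C(C)=C | intermediate
12 | tris(trimethylsilyl) dienol ether of 11 (not isolated) | C[Si](C)(C)OC(=O)C(=C)[C@@H]1C=CC(C)=C(O[Si](C)(C)C)[C@]1(O[Si](C)(C)C)[C@@H](O[Si](C)(C)C(C)(C)C)C(C)=C | intermediate
13 | C6 bromo enone, bromine trans to the C7 side chain, trimethylsilyl ester and C8 trimethylsilyl ether (not isolated) | C[Si](C)(C)OC(=O)C(=C)[C@@H]1[C@@H](Br)C=C(C)C(=O)[C@]1(O[Si](C)(C)C)[C@@H](O[Si](C)(C)C(C)(C)C)C(C)=C | intermediate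
14 | cis-fused α-methylene lactone enone (C3 ketone, C8 hydroxyl, C9 silyl ether) | C=C1C(=O)O[C@@H]2C=C(C)C(=O)[C@](O)([C@@H](O[Si](C)(C)C(C)(C)C)C(C)=C)[C@H]12 | intermediate
15 | allyl bromide | C=CCBr | starting material
16 | C3 allyl carbinol, trans 3,8-diol | C=C1C(=O)O[C@@H]2C=C(C)[C@@](O)(CC=C)[C@](O)([C@@H](O[Si](C)(C)C(C)(C)C)C(C)=C)[C@H]12 | intermediate
17 | trans-fused bicyclic 3,8-diol C9 silyl ether | C=C1C(=O)O[C@@H]2C=C(C)[C@@]3(O)CC=C(C)[C@H](O[Si](C)(C)C(C)(C)C)[C@]3(O)[C@H]12 | intermediate
18 | bicyclic 3,8,9-triol | C=C1C(=O)O[C@@H]2C=C(C)[C@@]3(O)CC=C(C)[C@H](O)[C@]3(O)[C@H]12 | intermediate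
19 | angelic acid | C/C=C(/C)C(=O)O | starting material
20 | (Z)-2-methylbut-2-en-1-ol | C/C=C(/C)CO | intermediate
21 | [(2S,3R)-2,3-dimethyloxiran-2-yl]methanol | OC[C@]1(C)O[C@@H]1C | intermediate
22 | (2R,3R)-2,3-dimethyloxirane-2-carboxylic acid | OC(=O)[C@]1(C)O[C@@H]1C | intermediate
23 | mixed anhydride of 22 with 2,4,6-trichlorobenzoic acid (not isolated) | O=C(OC(=O)c1c(Cl)cc(Cl)cc1Cl)[C@]2(C)O[C@@H]2C | intermediate
24 | bicyclic 3,8-diol C9 (2R,3R)-2,3-dimethyloxirane-2-carboxylate (precursor of the key step) | C=C1C(=O)O[C@@H]2C=C(C)[C@@]3(O)CC=C(C)[C@H](OC(=O)[C@]4(C)O[C@@H]4C)[C@]3(O)[C@H]12 | intermediate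
25 | Z,Z-cyclodecadiene-3,8-dione with fused methylene lactone and C9 epoxy ester (product of the key step) | C=C1C(=O)O[C@@H]2/C=C(/C)C(=O)C/C=C(/C)[C@H](OC(=O)[C@]3(C)O[C@@H]3C)C(=O)[C@H]12 | intermediate
26 | 8-hydroxy-3-oxo compound (8R) | C=C1C(=O)O[C@@H]2/C=C(/C)C(=O)C/C=C(/C)[C@H](OC(=O)[C@]3(C)O[C@@H]3C)[C@H](O)[C@H]12 | intermediate
27 | 3,8-diol (3S,8R) | C=C1C(=O)O[C@@H]2/C=C(/C)[C@@H](O)C/C=C(/C)[C@H](OC(=O)[C@]3(C)O[C@@H]3C)[C@H](O)[C@H]12 | intermediate
28 | CNP0137407.4, 3-acetate of 27 | C=C1C(=O)O[C@@H]2/C=C(/C)[C@@H](OC(C)=O)C/C=C(/C)[C@H](OC(=O)[C@]3(C)O[C@@H]3C)[C@H](O)[C@H]12 | target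

Total step count: 18. Longest linear sequence: 15 steps (steps 1–10 and 14–18); the epoxy acid branch is 3 steps (steps 11–13).

Least certain steps

Step 15 (key step). The locked antiperiplanar diol cannot use the fast cyclic plumbate pathway, so cleavage may be slow. Prolonged exposure of the forming dione to reagent and pyridine would then allow β-elimination of the lactone carboxylate, epimerisation or transannular aldol. Fallback: build the cis ring-fusion diol by tether-directed allyl transfer, setting out from 14. HF·pyridine removes the silyl group to give the C8,C9-dihydroxy lactone enone F1. Silylation of its secondary C9 hydroxyl with the strained pinacol-derived allylchlorosilane (2-allyl-2-chloro-4,4,5,5-tetramethyl-1,3,2-dioxasilolane, Et3N) places a Lewis-acidic allylsilane under the C3 ketone; intramolecular allyl transfer from the lower face and acidic methanol work-up should give the cis 3,8-diol allyl triol F2. Ring-closing metathesis gives the cis-fused bicyclic triol F3, and Yamaguchi esterification with 22 gives the cis-diol ester F4. Its diol can form the cyclic plumbate and should be cleaved by Pb(OAc)4 in CH2Cl2 at low temperature without pyridine, coming back to the route at 25.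

Step 2. The syn preference of the titanium enolate may be eroded by competition between chair and boat transition states, which would give the C9 epimer, and the allylic chloride may not tolerate warming of the enolate. Fallback: an open-transition-state Mukaiyama route setting out from 2. Trapping the kinetic enolate with Me3SiCl gives the cross-conjugated trimethylsilyl enol ether F5. Fluoride-catalysed addition to 3 (tris(diethylamino)sulfonium difluorotrimethylsilicate, THF, −78 °C) proceeds through a naked enolate and is syn-selective irrespective of enol ether geometry, giving the silylated syn aldol F6. Mild acid returns to the route at 6.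

Step 7. Bromination may be divided between C4 and C6 or between the two faces, and the γ-bromo enone may lose HBr to a dienone faster than the carboxylate closes the ring. Fallback: a tether-controlled halolactonisation that does not depend on facial selectivity, setting out from 11. The dienol ether 12 is protonated kinetically at C4 (oxalic acid, aqueous THF, 0 °C) to the deconjugated β,γ-unsaturated keto acid F7. Iodolactonisation (I2, NaHCO3, MeCN) closes the lactone on C6 from the face of the tether, giving the cis-fused C5 iodo lactone F8. DBU eliminates HI towards C4 and restores the enone, coming back at 14.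

Step 14. Acylation of the pseudo-axial, neopentyl-type C9 hydroxyl by an α-quaternary acid may stall, and forcing it risks opening the epoxide or acyl transfer. Fallback: esterify before ring A locks the hydroxyl, setting out from 16. HF·pyridine gives the monocyclic allyl triol F9, whose C9 hydroxyl sits on a freely rotating arm. Yamaguchi esterification with 22 (via 23) gives the monocyclic ester F10, and ring-closing metathesis then returns to the route at 24.

Step 16. Hydride delivery may be poorly face-selective on the flexible ten-membered ring, giving the C8 epimer, and conjugate reduction of the methylene lactone may compete. Fallback: invert instead of re-reducing, setting out from 25. If the reduction gives mainly the 8-epi alcohol F11, a Mitsunobu reaction with chloroacetic acid (PPh3, DIAD) inverts C8 to the chloroacetate F12. Thiourea with NaHCO3 in EtOH removes the chloroacetyl group selectively and comes back at 26.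

Step 17. The conformational bias of the macrocycle may override the catalyst, giving the 3-epimer, or reduction may be slow at the hindered enone. Fallback: use substrate control and invert during acetylation, setting out from 26. Luche reduction (NaBH4, CeCl3·7H2O, MeOH, −78 °C) gives the substrate-preferred 3-epi diol F13. A Mitsunobu reaction with acetic acid (PPh3, DIAD) at the less hindered allylic C3 hydroxyl installs the acetate with inversion and comes back at 28, bypassing step 18.

## Further compounds

F1 | step 15 | C8,C9-dihydroxy lactone enone (14 without the silyl group) | C=C1C(=O)O[C@@H]2C=C(C)C(=O)[C@](O)([C@@H](O)C(C)=C)[C@H]12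
F2 | step 15 | cis 3,8-diol allyl triol (C3 epimer of the desilylated 16) | C=C1C(=O)O[C@@H]2C=C(C)[C@](O)(CC=C)[C@](O)([C@@H](O)C(C)=C)[C@H]12
F3 | step 15 | cis-fused bicyclic 3,8,9-triol | C=C1C(=O)O[C@@H]2C=C(C)[C@]3(O)CC=C(C)[C@H](O)[C@]3(O)[C@H]12
F4 | step 15 | cis-fused bicyclic 3,8-diol C9 epoxy ester | C=C1C(=O)O[C@@H]2C=C(C)[C@]3(O)CC=C(C)[C@H](OC(=O)[C@]4(C)O[C@@H]4C)[C@]3(O)[C@H]12
F5 | step 2 | trimethylsilyl enol ether of 2 | ClCC(=C)[C@@H]1CC=C(C)C(O[Si](C)(C)C)=C1
F6 | step 2 | trimethylsilyl ether of 6 | ClCC(=C)[C@@H]1CC=C(C)C(=O)[C@H]1[C@@H](O[Si](C)(C)C)C(C)=C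
F7 | step 7 | β,γ-unsaturated keto acid (C5=C6 alkene, C4 epimers) | OC(=O)C(=C)[C@@H]1C=CC(C)C(=O)[C@]1(O)[C@@H](O[Si](C)(C)C(C)(C)C)C(C)=C
F8 | step 7 | cis-fused C5 iodo lactone (C4 epimers) | C=C1C(=O)O[C@@H]2[C@@H](I)C(C)C(=O)[C@](O)([C@@H](O[Si](C)(C)C(C)(C)C)C(C)=C)[C@H]12
F9 | step 14 | monocyclic allyl triol (16 without the silyl group) | C=C1C(=O)O[C@@H]2C=C(C)[C@@](O)(CC=C)[C@](O)([C@@H](O)C(C)=C)[C@H]12
F10 | step 14 | monocyclic allyl diol C9 epoxy ester | C=C1C(=O)O[C@@H]2C=C(C)[C@@](O)(CC=C)[C@](O)([C@@H](OC(=O)[C@]3(C)O[C@@H]3C)C(C)=C)[C@H]12
F11 | step 16 | 8-epi alcohol (C8 epimer of 26) | C=C1C(=O)O[C@@H]2/C=C(/C)C(=O)C/C=C(/C)[C@H](OC(=O)[C@]3(C)O[C@@H]3C)[C@@H](O)[C@H]12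
F12 | step 16 | C8 chloroacetate of 26 | C=C1C(=O)O[C@@H]2/C=C(/C)C(=O)C/C=C(/C)[C@H](OC(=O)[C@]3(C)O[C@@H]3C)[C@H](OC(=O)CCl)[C@H]12
F13 | step 17 | 3-epi diol (C3 epimer of 27) | C=C1C(=O)O[C@@H]2/C=C(/C)[C@H](O)C/C=C(/C)[C@H](OC(=O)[C@]3(C)O[C@@H]3C)[C@H](O)[C@H]12
A1 | alternative 1 | 3-methyltropone | CC1=CC(=O)C=CC=C1
A2 | alternative 1 | (1E)-1-acetoxy-2-methylbuta-1,3-diene | CC(=O)O/C=C(\C)C=C
A3 | alternative 1 | exo [6+4] adduct, acetoxy dimethyl bicyclo[4.4.1]undecatrienone | O=C1[C@H]2C(C)=CC=C[C@@H]1[C@@H](OC(C)=O)C(C)=CC2
A4 | alternative 2 | seco (Z)-iodoalkene C6 aldehyde C12 methyl ester (C3 silyl ether, C8/C9 acetonide) | I/C=C(/C)[C@@H](O[Si](C)(C)C(C)(C)C)C/C=C(/C)[C@@H]1OC(C)(C)O[C@@H]1[C@@H](C=O)CC(=O)OC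
A5 | alternative 2 | lactone-fused Z,Z-cyclodecadiene (C3 silyl ether, C8/C9 acetonide, no C13) | C1C(=O)O[C@@H]2/C=C(/C)[C@@H](O[Si](C)(C)C(C)(C)C)C/C=C(/C)[C@@H]3OC(C)(C)O[C@@H]3[C@H]12
A6 | alternative 3 | seco C4 (Z)-iodoalkene C3 aldehyde with methylene lactone and acetonide | C=C1C(=O)O[C@H](/C=C(/C)I)[C@@H]1[C@H]2OC(C)(C)O[C@H]2/C(C)=C\CC=O
A7 | alternative 3 | macrocyclic C3 alcohol with methylene lactone and acetonide | C=C1C(=O)O[C@@H]2/C=C(/C)[C@@H](O)C/C=C(/C)[C@@H]3OC(C)(C)O[C@@H]3[C@H]12
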